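Read each flask by its end share: the target made, taken over its smaller charge, the limiting reagent.

| flask | starting material | reagent | time |
|---|---|---|---|
| blue | 300 mM | 360 mM |  |
| red | 150 mM | 210 mM |  |
| ochre | 900 mM | 360 mM |  |
| green | 300 mM | 540 mM |  |
| amber | 150 mM | 720 mM | 160 min |

| run | time / min | [target] / mM |
|---|---|---|
| blue run | 9.1 | 45 |
| blue run | 28 | 93 |
| blue run | 53 | 115 |
| blue run | 84 | 121 |
| blue run | 120 | 139 |
| blue run | 160 | 140 |
| red run | 9.1 | 15 |
| red run | 28 | 22 |
| red run | 53 | 44 |
| red run | 84 | 57 |
| red run | 120 | 55 |
| red run | 160 | 61 |
| ochre run | 9.1 | 116 |
| ochre run | 28 | 173 |
| ochre run | 53 | 180 |
| ochre run | 84 | 176 |
| ochre run | 120 | 181 |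
| ochre run | 160 | 179 |
| green run | 9.1 | 65 |
| green run | 28 | 125 |
| green run | 53 | 137 |
| green run | 84 | 148 |
| green run | 120 | 144 |
| green run | 160 | 139 |

(scatter of a reading: 4 mM)

- Overall: starting material + reagent -> target.
- Constant volume, constant temperature.
- "The second partner" is reagent.
- An order is taken over about fifteen percent of the charge, up and down.

- order of the initial rate in [reagent], near the charge of the blue run, the rate being that where two percent of its starting material are target
- order of the initial rate in [starting material], near the charge of the blue run, the rate being that where two percent of its starting material are target (one fixed amount of target, the same in the runs compared)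
- target in the amber run at 160 min, as a share of the starting material charged
- which of these the readings show (the second partner is lost by itself / the product binds the second partner / the product speeds the reaction / nothing beyond the main steps / the second partner pairs with itself)

The red flask gives 38.7% as its end share, the mean of its last two target readings over its smaller charge.

Turn reagent first. From blue to green it rises 1.50 times over the same 300 mM of starting material, the smaller charge in both flasks. By hand, the rate follows and the end stays. The readings agree: the green target at 9.1 min reads 1.44 times the blue one, and the end shares are 46.5% in blue and 47.2% in green.

Turn starting material next. From blue to ochre it rises 3.00 times, and reagent becomes the smaller charge. By hand, the rate follows again. The ochre target at 9.1 min reads 2.58 times the blue one, and the ochre end share, counted on reagent, is 50.0%. Both orders therefore stand near first order.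

Shrink both charges. A fixed split would hold the share, but the red flask ends lower than blue. The reckoning here reads this as the product speeding the reaction.

Time remains. Starting material falls at least as fast as target rises, and the amber flask keeps at least 570 mM of reagent. The red target at 9.1 min, taken as an early rate over the two red charges, then gives an estimate of 0.846% of the amber starting material left at 160 min, hardly any. The amber flask has the red smaller charge, so this reckoning puts it near 38.7%.

The forecast differs: 52% (43% to 63%), orders 0.95 in reagent and 0.95 in starting material, and "the second partner pairs with itself", on the ground that “every run stops dead with both partners unused, so reagent is being destroyed”.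

    starting material + reagent → target (0.05526 L mol⁻¹ min⁻¹)
    starting material + reagent → side product (0.1026 L mol⁻¹ min⁻¹)
    starting material + reagent + target → 2 target (0.6360 L² mol⁻² min⁻¹)

The amber flask gives 41.7% at 160 min, 10 percentage points under the forecast and 3 points over the red end share. The orders are 1.0 in reagent and 1.1 in starting material, and the readings show that the product speeds the reaction. A power-law fit to the earlier runs puts the amber flask at 89.2%. The blue flask has twice the red smaller charge, and the red end share would give it 116 mM, less than the 140 mM it reads at 160 min.

Readings and results are simulated for substances that don't exist; noise was put on by code.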